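# Proposed total synthesis of CNP0118407.2 through a dearomative conjunctive coupling of a benzofuranyl boronate

## Structural features

The target consists of two trans-2,3-diaryl-2,3-dihydrobenzofurans joined by one sp3–sp2 bond from C3 of unit 1 (unprimed) to C6' of unit 2 (primed). Unit 1 carries a hydroxyl at C4, an (E)-4-hydroxystyryl group at C6 and a 4-hydroxyphenyl group at C2. Unit 2 carries a hydroxyl at C4', a 2,4-dihydroxyphenyl group at C2' and a 3,5-dihydroxyphenyl group at C3'. The four stereocentres form two adjacent pairs, C2/C3 and C2'/C3', all R and trans within each ring; the benzo ring of unit 2 (ring B) separates the pairs, so neither pair can direct the other. The fragile parts are the eight free phenols (air oxidation), the stilbene (acid, light), the doubly benzylic C3–H and C3'–H, and the benzylic ether bonds O1–C2 and above all O1'–C2', which ionises easily because C2' bears an ortho,para-dioxygenated aryl group. The real difficulties are absolute control of two remote stereo-pairs, the congested C3–C6' bond (C3 lies between the C2 aryl group and the peri oxygen on C4), and the absence of functional handles on carbons that carry only aryl groups. The key step uses the C2'=C3' enol-ether double bond of a flat 4-oxygenated 6-chlorobenzofuran: both aryl–carbon bonds of unit 2 and both of its stereocentres are set across that bond in one operation, and the trans relationship follows from the mechanism.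

## Logic of the disconnections

**29 to 28.** The eight O–CH3 bonds are cut last. Methyl is the one phenol protection that is inert to organolithiums, to iridium C–H borylation, to the rhodium carbene of the unit 1 ring closure (no activated C–H next to the carbene), to fluoride, to nickel radical chemistry and to palladium. The gain is that every earlier intermediate is non-polar and air-stable. The demand is one forcing Lewis-acid step on a molecule with a stilbene and two benzylic ether rings.

**28 to 26 and 27.** The C6–vinyl bond is cut so that the stilbene appears only after all radical, carbene and organolithium steps. This removes an eight-carbon arm and leaves 26 with no alkene. The forward step must be an E-selective Heck reaction on an aryl chloride.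

**26 to 25 and 15.** The C3–C6' bond is the only link between the two units, and cutting it gives two dihydrobenzofurans of similar size. C3 is handled as a radical released from a redox-active ester, so its configuration need not be carried: it is set in the coupling by the neighbouring C2 aryl group. The forward step must capture the radical anti to that aryl group, leave the C6–Cl bond of 25 alone, and needs the unit 2 partner as a boron nucleophile.

**15 to 14 to 13.** C6'–B is traced back to C6'–Cl and C2'–H to C2'–B. Chlorine is the one spectator that survives C2 lithiation and triflate-selective palladium chemistry and can still be turned into boron in one step. The boron on C2' is what the key step leaves behind. The demand is a protodeboronation that retains configuration at the tertiary benzylic carbon.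

**13 to 6, 8 and 10 (key disconnection).** The C2'–aryl and C3'–aryl bonds are cut together. This reduces unit 2 to three flat, achiral pieces of similar size and creates both stereocentres in the step that joins them. The forward step needs face selection by a chiral ligand on palladium, anti migration from boron, and a metallate shift that is faster than plain transmetalation. For that reason 8 is made from a boronic acid and never meets a halide salt, 6 is lithiated by deprotonation, and the base is kept slightly below one equivalent.

**25 to 24 to 22 to 21.** The C2–C3 bond of unit 1 is cut (the ester changes are trivial). An aryl ester carbene inserts into the benzylic ether CH2 and sets C2 under catalyst control; C3 remains adjustable, first through the ester enolate and later as a radical. The demand is an enantioselective 1,5-insertion with a di-ortho-substituted aryl diazoacetate, in which the methoxy C–H bonds must not compete.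

**21 to 20 to 17 and 18 to 6.** The diazo group, the O–CH2 ether bond and the C2 carbonyl oxygen are removed in turn. This leads back to the same benzofuran 6 that serves unit 2, so one benzofuran synthesis feeds both halves and fixes the substitution pattern of both benzo rings. The forward steps need a C–H borylation of 6 that touches only C2 and spares the aryl chloride, and a phenoxide alkylation that is faster than relactonisation.

**6 to 5 to 2 and 3 to 1.** The furan ring is cut at O1–C7a and C2–C3, and the carboxyl group is added back at C2. The symmetric difluoroaldehyde 1 fixes the 4-oxygen, 6-chloro pattern without regiochemical ambiguity. The demand is two successive SNAr reactions in the right order, the second on a ring already deactivated by a methoxy group.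

**8 to 7 and 10 to 9.** A B–O ester exchange and an O–S bond lead to two cheap aromatic starting materials; the only demand is that 8 be free of halide.

## Other disconnections considered

Alternative 1: The cut runs through ring B of unit 2, at C5'–C6' and C3a'–C4', so ring B is grown from a chain already attached to C3 of a finished unit 1.

- Forward step: the enone (E)-4-[(2R,3R)-4-methoxy-2-(4-methoxyphenyl)-6-[(E)-4-methoxystyryl]-2,3-dihydrobenzofuran-3-yl]but-3-en-2-one (A1) would take up a malonate diester by Michael addition. The methyl ketone enolate would then close onto one malonate ester in a Claisen condensation to give the dioxocyclohexane carboxylate A2.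
- In favour: cheap reagents and a reaction type with abundant precedent. The C3–C6' bond is never made by cross-coupling, because C6' grows from an atom already bonded to C3. On this point the alternative is better than the chosen plan, which depends on a nickel radical coupling at a hindered carbon.
- Against: A2 is only a precursor of ring B. The ester must be lost, the dione aromatised (an oxidation in the presence of the stilbene and two benzylic C–H bonds), and the two oxygens differentiated. C2' and C3' with their aryl groups would still have to be added, with nothing but the distant centres of unit 1 to control them. The base also threatens A1: deprotonation at C3, gamma to the ketone, opens the way to epimerisation or to beta-elimination of the O1–C2 bond.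
- Comparison: structurally the alternative builds a ring and no lasting stereocentre, whereas the chosen step builds two bonds and both stereocentres of unit 2 on an intact arene. Mechanistically it is the safer of the two. In step economy it is worse, since at least five further operations would be needed to reach the stage that 14 represents.

Alternative 2: Both dihydrofuran rings are cut at once, at C2–C3 and C2'–C3'.

- Forward step: the precursor would be the bis-hydrazone A3, in which each future C3 is a diaryl ketone carbon and each future C2 is the CH2 of an aryl benzyl ether. Oxidation in the flask would turn both hydrazone groups of A3 into diazo groups, and a chiral dirhodium tetracarboxylate such as Rh2(R-PTAD)4 would close each ring by 1,5 insertion of the donor–donor carbene into the neighbouring benzylic C–H bond, giving the cis,cis aryl bromide A4.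
- In favour: two rings, two C–C bonds and four stereocentres in one operation, from a precursor made by ether and ketone formation, with precedent for the single insertion on simpler substrates. In step count after fragment assembly it is better than the chosen plan, and in precedent for the bond-forming event it is also better.
- Against: the insertion gives the cis ring, so A4 would have C3 and C3' right and C2 and C2' wrong. Both would have to be inverted by acid-mediated opening and reclosure on an advanced intermediate. That should be easy at C2' (2,4-dimethoxyphenyl) and sluggish at C2 (4-methoxyphenyl), and it acts on the most fragile bonds of the molecule. Two catalyst-controlled insertions in one molecule also turn any shortfall in selectivity into diastereomers. Both ketone carbons of A3 lie between two ortho substituents, so hydrazone formation and oxidation are expected to be slow.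
- Comparison: structurally the alternative treats both units alike and is more convergent. Mechanistically the chosen step gives trans directly by anti migration, while the alternative gives cis and needs correction at two centres. In step economy the alternative wins if both epimerisations work and loses its advantage if they do not.

Alternative 3: The dihydrofuran ring of unit 2 is cut at C3'–C3a' and O1'–C2', and ring B is carried as a cyclohexane-1,3-dione.

- Forward step: the rhodium carbene from the diazo dione A5 would add to the electron-rich E-stilbene A6 under a chiral dirhodium carboxylate such as Rh2(S-PTTL)4 in a formal [3+2] annulation. The carbene carbon bonds to the alkene carbon next to the 3,5-dimethoxyphenyl ring, positive charge develops on the carbon bearing the better donor (2,4-dimethoxyphenyl), and a dione oxygen closes onto it to give the trans tetrahydrobenzofuranone A7.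
- In favour: trans is the thermodynamic outcome of a stepwise closure, the two different aryl groups dictate the regiochemistry in the required sense, and the partners are simple. In regio- and diastereocontrol it is the equal of the chosen step, and in precedent for the bond-forming event it is better.
- Against: enantiocontrol is the weak point with acceptor–acceptor carbenes and a 1,2-disubstituted trans alkene, because the stepwise path gives the zwitterion time to escape the catalyst. Ring B must then be aromatised, and dehydrogenation conditions can just as well remove the C2' and C3' hydrogens and give the fully aromatic benzofuran. The C6' substituent arrives as an ester, which is not a handle for the bond to C3 and would need several steps of conversion, whereas the chlorine of 14 is one step from boron.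
- Comparison: structurally both plans make the same ring with the same two aryl groups, one from an aromatic benzofuran and the other from a non-aromatic dione. Mechanistically the chosen step takes trans from a stereospecific anti migration and its absolute sense from ligand-bound palladium; the alternative takes trans from equilibration and its absolute sense from a less reliable carbene addition. In step economy the alternative is equal up to A7 and worse afterwards.

Key step: step 6

Assumption: the sense of induction of Rh2(S-PTTL)4 (step 12) is assigned by analogy with simpler substrates; if a first run shows the opposite sense, the mirror-image catalyst is used, both antipodes being available. Both antipodes of the MandyPhos ligand (step 6) are also available, and a first run settles the choice between them.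

## Route

Step 1
Reactants: 1 4-chloro-2,6-difluorobenzaldehyde
Product: 2 4-chloro-2-fluoro-6-methoxybenzaldehyde
Conditions: NaOMe (1.05 equiv), MeOH, 0 °C to rt
Reagents that add atoms: sodium methoxide, [Na+].[O-]C
Why: SNAr at a fluorine ortho to the formyl group; fluoride leaves far faster than the para chloride, and the new methoxy group deactivates the ring so that one equivalent should stop at monosubstitution.

Step 2
Reactants: 2 4-chloro-2-fluoro-6-methoxybenzaldehyde; 3 methyl glycolate
Product: 5 6-chloro-4-methoxybenzofuran-2-carboxylic acid, via methyl 6-chloro-4-methoxybenzofuran-2-carboxylate 4 (not isolated)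
Conditions: 3 (1.3 equiv), Cs2CO3 (2.5 equiv), DMSO, 90 °C; then 2 M aq. NaOH, 60 °C; then aq. HCl to pH 2
Reagents that add atoms: sodium hydroxide, [Na+].[OH-]
Why: Tandem SNAr and intramolecular aldol (Knoevenagel-type) condensation: the glycolate alkoxide displaces the remaining ortho fluorine, the aryloxyacetate enolate closes onto the aldehyde and dehydration gives the aromatic furan; hydroxide then saponifies the ester in the same flask.

Step 3
Reactants: 5 6-chloro-4-methoxybenzofuran-2-carboxylic acid
Product: 6 6-chloro-4-methoxybenzofuran
Conditions: Ag2CO3 (10 mol%), AcOH (5 mol%), DMSO, 120 °C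
Reagents that add atoms: none
Why: Silver-catalysed protodecarboxylation of a heteroaryl-2-carboxylic acid through an aryl–silver species that is protonated; the aryl chloride and the methyl ether are not affected.

Step 4
Reactants: 7 2,4-dimethoxyphenylboronic acid
Product: 8 2-(2,4-dimethoxyphenyl)-4,4,5,5-tetramethyl-1,3,2-dioxaborolane
Conditions: pinacol (1.05 equiv), toluene, reflux (Dean–Stark)
Reagents that add atoms: pinacol, CC(C)(O)C(C)(C)O
Why: Condensation of a boronic acid with a 1,2-diol (boronic esterification); this source gives the ester free of halide salts, which would inhibit step 6.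

Step 5
Reactants: 9 3,5-dimethoxyphenol
Product: 10 3,5-dimethoxyphenyl trifluoromethanesulfonate
Conditions: Tf2O (1.1 equiv), pyridine (2 equiv), CH2Cl2, 0 °C
Reagents that add atoms: trifluoromethanesulfonic anhydride, O=S(=O)(OS(=O)(=O)C(F)(F)F)C(F)(F)F
Why: O-sulfonylation of a phenol; the triflate is the non-coordinating leaving group needed for a cationic arylpalladium in step 6.

Step 6
Reactants: 6 6-chloro-4-methoxybenzofuran; 8 2-(2,4-dimethoxyphenyl)-4,4,5,5-tetramethyl-1,3,2-dioxaborolane; 10 3,5-dimethoxyphenyl trifluoromethanesulfonate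
Product: 13 (2R,3R)-6-chloro-2-(2,4-dimethoxyphenyl)-3-(3,5-dimethoxyphenyl)-4-methoxy-2-(4,4,5,5-tetramethyl-1,3,2-dioxaborolan-2-yl)-2,3-dihydrobenzofuran (aryl groups trans), via 6-chloro-2-lithio-4-methoxybenzofuran 11 (not isolated), via lithium (6-chloro-4-methoxybenzofuran-2-yl)(2,4-dimethoxyphenyl)pinacolatoborate 12 (not isolated)
Conditions: 6 (1.2 equiv), n-BuLi (1.15 equiv), THF, −78 °C, 30 min; 8 (1.2 equiv), −78 to 0 °C; then 10 (1.0 equiv), Pd(OAc)2 (3 mol%), MandyPhos (3.6 mol%, enantiomer chosen for the 2R,3R configuration of 13), THF, 60 °C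
Reagents that add atoms: none
Why: Proposed new method: deprotonation of 6 at C2 and addition to 8 give the four-coordinate boronate 12; the triflate 10 adds oxidatively to zerovalent palladium and the cationic arylpalladium binds the electron-rich C2'=C3' enol-ether bond at C3', which triggers a 1,2-shift of the 2,4-dimethoxyphenyl group from boron to C2' anti to palladium, and reductive elimination with retention then forms the C3'–aryl bond; the closest known reactions are the enantioselective palladium-catalysed conjunctive coupling of alkenyl boron ate complexes with aryl triflates and the dearomative three-component coupling of indol-2-yl boronates with allylpalladium electrophiles. No ring is closed; the furan ring gives up its modest aromaticity and the oxygen O1' stabilises the positive charge that develops at C2' during the shift. C3' is set by the face of the boronate to which the ligand-bound arylpalladium is delivered (catalyst control), and C2' follows from the strict anti relationship of migrating group and palladium, so the two aryl groups must end up trans and boron cis to the C3' aryl group. The step needs the metallate shift to win over direct transmetalation of the benzofuranyl or aryl group; the halide-free and hydroxide-free ate complex and the wide-bite-angle bisphosphine are meant to secure this. It also needs the C6'–Cl bond to stay intact, which the much faster oxidative addition of the triflate at 60 °C should provide, and the slight deficit of n-BuLi keeps butyl ate complexes out. Beta-hydride elimination cannot interfere because C2' is fully substituted and C3a' is aromatic.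

Step 7
Reactants: 13 (2R,3R)-6-chloro-2-(2,4-dimethoxyphenyl)-3-(3,5-dimethoxyphenyl)-4-methoxy-2-(4,4,5,5-tetramethyl-1,3,2-dioxaborolan-2-yl)-2,3-dihydrobenzofuran
Product: 14 (2R,3R)-6-chloro-2-(2,4-dimethoxyphenyl)-3-(3,5-dimethoxyphenyl)-4-methoxy-2,3-dihydrobenzofuran
Conditions: CsF (1.5 equiv), H2O (1.5 equiv), 1,4-dioxane, 45 °C
Reagents that add atoms: none
Why: Fluoride-promoted protodeboronation of a tertiary benzylic boronic ester: the fluoride ate complex is protonated at carbon by water on the face that carried boron (retention), so the trans diaryl relationship is kept; trans is also the more stable arrangement at C2'.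

Step 8
Reactants: 14 (2R,3R)-6-chloro-2-(2,4-dimethoxyphenyl)-3-(3,5-dimethoxyphenyl)-4-methoxy-2,3-dihydrobenzofuran
Product: 15 [(2R,3R)-2-(2,4-dimethoxyphenyl)-3-(3,5-dimethoxyphenyl)-4-methoxy-2,3-dihydrobenzofuran-6-yl]boronic acid
Conditions: B2(OH)4 (3 equiv), PdCl(XPhos)(2'-aminobiphenyl-2-yl) (2 mol%), XPhos (4 mol%), KOAc (3 equiv), EtOH, 80 °C
Reagents that add atoms: tetrahydroxydiboron, OB(O)B(O)O
Why: Miyaura-type borylation of an aryl chloride with tetrahydroxydiboron under a bulky biarylphosphine palladium catalyst gives the boronic acid directly; the chloride is meta to both ring oxygens and not deactivated by resonance, and no stereocentre is involved.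

Step 9
Reactants: 6 6-chloro-4-methoxybenzofuran
Product: 17 6-chloro-4-methoxybenzofuran-2(3H)-one, via 2-(6-chloro-4-methoxybenzofuran-2-yl)-4,4,5,5-tetramethyl-1,3,2-dioxaborolane 16 (not isolated)
Conditions: B2pin2 (1.0 equiv), [Ir(OMe)(cod)]2 (1.5 mol%), 4,4'-di-tert-butyl-2,2'-bipyridine (3 mol%), THF, 50 °C; evaporate; then KHSO5 (as 2KHSO5·KHSO4·K2SO4, 1.1 equiv), acetone/H2O, 0 °C to rt
Reagents that add atoms: potassium peroxymonosulfate, [K+].[O-]S(=O)(=O)OO
Why: Iridium-catalysed C–H borylation of a benzofuran goes to the C–H bond next to the ring oxygen; here C5 and C7 each sit between two substituents and C3 lies peri to the methoxy group, so only C2 should react and the aryl chloride is left alone. Peroxymonosulfate then exchanges C–B for C–O and the 2-hydroxybenzofuran tautomerises to the lactone, so that C2 of 6 becomes the carboxyl carbon and C3 the future carbene carbon of unit 1.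

Step 10
Reactants: 17 6-chloro-4-methoxybenzofuran-2(3H)-one; 18 4-methoxybenzyl chloride
Product: 20 methyl 2-{4-chloro-2-methoxy-6-[(4-methoxyphenyl)methoxy]phenyl}acetate, via methyl 2-(4-chloro-2-hydroxy-6-methoxyphenyl)acetate 19 (not isolated)
Conditions: MeOH, H2SO4 (cat.), reflux; NaHCO3, concentrate; then 18 (1.2 equiv), K2CO3 (2 equiv), n-Bu4NI (10 mol%), DMF, rt
Reagents that add atoms: methanol, CO
Why: Acid-catalysed methanolysis opens the lactone to the hydroxy ester, and Williamson etherification of the phenoxide with the reactive benzylic chloride installs the CH2 that becomes C2 together with its aryl group; O-alkylation is expected to outrun relactonisation.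

Step 11
Reactants: 20 methyl 2-{4-chloro-2-methoxy-6-[(4-methoxyphenyl)methoxy]phenyl}acetate
Product: 21 methyl 2-{4-chloro-2-methoxy-6-[(4-methoxyphenyl)methoxy]phenyl}-2-diazoacetate
Conditions: p-ABSA (1.3 equiv), DBU (1.5 equiv), MeCN, 0 °C to rt
Reagents that add atoms: 4-acetamidobenzenesulfonyl azide, CC(=O)Nc1ccc(cc1)S(=O)(=O)N=[N+]=[N-]
Why: Regitz diazo transfer to the aryl acetate enolate, the standard access to aryl diazoacetates.

Step 12
Reactants: 21 methyl 2-{4-chloro-2-methoxy-6-[(4-methoxyphenyl)methoxy]phenyl}-2-diazoacetate
Product: 22 methyl (2R,3S)-6-chloro-4-methoxy-2-(4-methoxyphenyl)-2,3-dihydrobenzofuran-3-carboxylate (cis)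
Conditions: Rh2(S-PTTL)4 (1 mol%), toluene, −60 °C, slow addition of 21
Reagents that add atoms: none
Why: Enantioselective intramolecular 1,5 C–H insertion of a rhodium donor–acceptor carbene into the benzylic ether CH2, which is activated by oxygen and by the 4-methoxyphenyl ring and should react far faster than the primary C–H bonds of the ortho methoxy group. The chiral carboxylate ligands select one of the two enantiotopic hydrogens and so set C2 (R); the concerted insertion gives the cis ester as the kinetic product.

Step 13
Reactants: 22 methyl (2R,3S)-6-chloro-4-methoxy-2-(4-methoxyphenyl)-2,3-dihydrobenzofuran-3-carboxylate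
Product: 24 (2R,3R)-6-chloro-4-methoxy-2-(4-methoxyphenyl)-2,3-dihydrobenzofuran-3-carboxylic acid (trans), via methyl (2R,3R)-6-chloro-4-methoxy-2-(4-methoxyphenyl)-2,3-dihydrobenzofuran-3-carboxylate 23 (not isolated)
Conditions: NaOMe (0.5 equiv), MeOH/THF, 50 °C; then 2 M aq. NaOH, 50 °C; then aq. HCl to pH 3
Reagents that add atoms: sodium hydroxide, [Na+].[OH-]
Why: Base-mediated epimerisation through the ester enolate moves C3 to the more stable trans arrangement (thermodynamic control) while the non-acidic C2 is untouched, and saponification follows in the same flask; a single diastereomer is wanted only for ease of handling, since C3 is reset in step 15.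

Step 14
Reactants: 24 (2R,3R)-6-chloro-4-methoxy-2-(4-methoxyphenyl)-2,3-dihydrobenzofuran-3-carboxylic acid
Product: 25 4,5,6,7-tetrachloro-1,3-dioxoisoindolin-2-yl (2R,3R)-6-chloro-4-methoxy-2-(4-methoxyphenyl)-2,3-dihydrobenzofuran-3-carboxylate
Conditions: N-hydroxytetrachlorophthalimide (1.05 equiv), DIC (1.1 equiv), DMAP (5 mol%), CH2Cl2, rt
Reagents that add atoms: N-hydroxytetrachlorophthalimide, ON1C(=O)c2c(Cl)c(Cl)c(Cl)c(Cl)c2C1=O
Why: Carbodiimide (Steglich-type) esterification gives the redox-active ester; any epimerisation at C3 during activation is of no consequence because C3 becomes a radical in the next step.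

Step 15
Reactants: 25 4,5,6,7-tetrachloro-1,3-dioxoisoindolin-2-yl (2R,3R)-6-chloro-4-methoxy-2-(4-methoxyphenyl)-2,3-dihydrobenzofuran-3-carboxylate; 15 [(2R,3R)-2-(2,4-dimethoxyphenyl)-3-(3,5-dimethoxyphenyl)-4-methoxy-2,3-dihydrobenzofuran-6-yl]boronic acid
Product: 26 (2R,3R)-6-chloro-3-[(2R,3R)-2-(2,4-dimethoxyphenyl)-3-(3,5-dimethoxyphenyl)-4-methoxy-2,3-dihydrobenzofuran-6-yl]-4-methoxy-2-(4-methoxyphenyl)-2,3-dihydrobenzofuran
Conditions: 15 (2 equiv), NiCl2·6H2O (20 mol%), 4,7-diphenyl-1,10-phenanthroline (22 mol%), Et3N (10 equiv), 1,4-dioxane/DMF 10:1, 75 °C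
Reagents that add atoms: none
Why: Nickel-catalysed decarboxylative arylation of a secondary redox-active ester with an arylboronic acid: electron transfer to the ester releases CO2 and the planar benzylic C3 radical, which is captured by arylnickel, and reductive elimination forms C3–C6'. C3 is set under substrate control, nickel approaching the ring face anti to the C2 aryl group to give the trans ring; the centres of 15 and C2 take no part, and the electron-rich aryl chloride should be inert under these conditions.

Step 16
Reactants: 26 (2R,3R)-6-chloro-3-[(2R,3R)-2-(2,4-dimethoxyphenyl)-3-(3,5-dimethoxyphenyl)-4-methoxy-2,3-dihydrobenzofuran-6-yl]-4-methoxy-2-(4-methoxyphenyl)-2,3-dihydrobenzofuran; 27 4-methoxystyrene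
Product: 28 (2R,3R)-3-[(2R,3R)-2-(2,4-dimethoxyphenyl)-3-(3,5-dimethoxyphenyl)-4-methoxy-2,3-dihydrobenzofuran-6-yl]-4-methoxy-2-(4-methoxyphenyl)-6-[(E)-2-(4-methoxyphenyl)ethenyl]-2,3-dihydrobenzofuran
Conditions: 27 (2 equiv), Pd2(dba)3 (2.5 mol%), [HP(t-Bu)3]BF4 (10 mol%), Cy2NMe (1.5 equiv), 1,4-dioxane, 110 °C
Reagents that add atoms: none
Why: Mizoroki–Heck reaction of an aryl chloride under a bulky trialkylphosphine palladium catalyst; syn insertion at the terminal alkene carbon and syn beta-hydride elimination give the E-stilbene, and the substrate contains only ethers and C–H bonds besides the chloride.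

Step 17
Reactants: 28 (2R,3R)-3-[(2R,3R)-2-(2,4-dimethoxyphenyl)-3-(3,5-dimethoxyphenyl)-4-methoxy-2,3-dihydrobenzofuran-6-yl]-4-methoxy-2-(4-methoxyphenyl)-6-[(E)-2-(4-methoxyphenyl)ethenyl]-2,3-dihydrobenzofuran
Product: 29 (2R,3R)-3-[(2R,3R)-2-(2,4-dihydroxyphenyl)-3-(3,5-dihydroxyphenyl)-4-hydroxy-2,3-dihydrobenzofuran-6-yl]-2-(4-hydroxyphenyl)-6-[(E)-2-(4-hydroxyphenyl)ethenyl]-2,3-dihydrobenzofuran-4-ol (CNP0118407.2)
Conditions: BBr3 (24 equiv), CH2Cl2, −78 °C to rt, argon, dark; MeOH at −78 °C; aq. NaHCO3
Reagents that add atoms: none
Why: Lewis-acid cleavage of aryl methyl ethers (bromide attacks the methyl group of the boron-complexed ether), the usual last step for permethylated oligostilbenes. No C–C bond is touched, and a reversible opening of the O1'–C2' bond should reclose to the more stable trans ring because C3' is not affected.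

## Compound list

1 | 4-chloro-2,6-difluorobenzaldehyde | O=Cc1c(F)cc(Cl)cc1F | starting material
2 | 4-chloro-2-fluoro-6-methoxybenzaldehyde | COc1cc(Cl)cc(F)c1C=O | intermediate
3 | methyl glycolate | COC(=O)CO | starting material
4 | methyl 6-chloro-4-methoxybenzofuran-2-carboxylate | COC(=O)c1cc2c(OC)cc(Cl)cc2o1 | intermediate
5 | 6-chloro-4-methoxybenzofuran-2-carboxylic acid | OC(=O)c1cc2c(OC)cc(Cl)cc2o1 | intermediate
6 | 6-chloro-4-methoxybenzofuran | COc1cc(Cl)cc2occc12 | intermediate
7 | 2,4-dimethoxyphenylboronic acid | COc1ccc(B(O)O)c(OC)c1 | starting material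
8 | 2-(2,4-dimethoxyphenyl)-4,4,5,5-tetramethyl-1,3,2-dioxaborolane | COc1ccc(B2OC(C)(C)C(C)(C)O2)c(OC)c1 | intermediate
9 | 3,5-dimethoxyphenol | COc1cc(O)cc(OC)c1 | starting material
10 | 3,5-dimethoxyphenyl trifluoromethanesulfonate | COc1cc(OC)cc(OS(=O)(=O)C(F)(F)F)c1 | intermediate
11 | 6-chloro-2-lithio-4-methoxybenzofuran | [Li]c1cc2c(OC)cc(Cl)cc2o1 | intermediate
12 | lithium (6-chloro-4-methoxybenzofuran-2-yl)(2,4-dimethoxyphenyl)pinacolatoborate | [Li+].COc1ccc(c(OC)c1)[B-]1(OC(C)(C)C(C)(C)O1)c1cc2c(OC)cc(Cl)cc2o1 | intermediate
13 | (2R,3R)-6-chloro-2-(2,4-dimethoxyphenyl)-3-(3,5-dimethoxyphenyl)-4-methoxy-2-(4,4,5,5-tetramethyl-1,3,2-dioxaborolan-2-yl)-2,3-dihydrobenzofuran | Clc1cc(OC)c2c(c1)O[C@@](B1OC(C)(C)C(C)(C)O1)(c1ccc(OC)cc1OC)[C@@H]2c1cc(OC)cc(OC)c1 | intermediate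
14 | (2R,3R)-6-chloro-2-(2,4-dimethoxyphenyl)-3-(3,5-dimethoxyphenyl)-4-methoxy-2,3-dihydrobenzofuran | Clc1cc(OC)c2c(c1)O[C@@H](c1ccc(OC)cc1OC)[C@@H]2c1cc(OC)cc(OC)c1 | intermediate
15 | [(2R,3R)-2-(2,4-dimethoxyphenyl)-3-(3,5-dimethoxyphenyl)-4-methoxy-2,3-dihydrobenzofuran-6-yl]boronic acid | OB(O)c1cc(OC)c2c(c1)O[C@@H](c1ccc(OC)cc1OC)[C@@H]2c1cc(OC)cc(OC)c1 | intermediate
16 | 2-(6-chloro-4-methoxybenzofuran-2-yl)-4,4,5,5-tetramethyl-1,3,2-dioxaborolane | COc1cc(Cl)cc2oc(B3OC(C)(C)C(C)(C)O3)cc12 | intermediate
17 | 6-chloro-4-methoxybenzofuran-2(3H)-one | COc1cc(Cl)cc2OC(=O)Cc12 | intermediate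
18 | 4-methoxybenzyl chloride | COc1ccc(CCl)cc1 | starting material
19 | methyl 2-(4-chloro-2-hydroxy-6-methoxyphenyl)acetate | COC(=O)Cc1c(O)cc(Cl)cc1OC | intermediate
20 | methyl 2-{4-chloro-2-methoxy-6-[(4-methoxyphenyl)methoxy]phenyl}acetate | COC(=O)Cc1c(OC)cc(Cl)cc1OCc1ccc(OC)cc1 | intermediate
21 | methyl 2-{4-chloro-2-methoxy-6-[(4-methoxyphenyl)methoxy]phenyl}-2-diazoacetate | COC(=O)C(=[N+]=[N-])c1c(OC)cc(Cl)cc1OCc1ccc(OC)cc1 | intermediate
22 | methyl (2R,3S)-6-chloro-4-methoxy-2-(4-methoxyphenyl)-2,3-dihydrobenzofuran-3-carboxylate (cis) | Clc1cc(OC)c2c(c1)O[C@@H](c1ccc(OC)cc1)[C@H]2C(=O)OC | intermediate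
23 | methyl (2R,3R)-6-chloro-4-methoxy-2-(4-methoxyphenyl)-2,3-dihydrobenzofuran-3-carboxylate (trans) | Clc1cc(OC)c2c(c1)O[C@@H](c1ccc(OC)cc1)[C@@H]2C(=O)OC | intermediate
24 | (2R,3R)-6-chloro-4-methoxy-2-(4-methoxyphenyl)-2,3-dihydrobenzofuran-3-carboxylic acid | Clc1cc(OC)c2c(c1)O[C@@H](c1ccc(OC)cc1)[C@@H]2C(=O)O | intermediate
25 | 4,5,6,7-tetrachloro-1,3-dioxoisoindolin-2-yl (2R,3R)-6-chloro-4-methoxy-2-(4-methoxyphenyl)-2,3-dihydrobenzofuran-3-carboxylate | Clc1cc(OC)c2c(c1)O[C@@H](c1ccc(OC)cc1)[C@@H]2C(=O)ON1C(=O)c2c(Cl)c(Cl)c(Cl)c(Cl)c2C1=O | intermediate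
26 | (2R,3R)-6-chloro-3-[(2R,3R)-2-(2,4-dimethoxyphenyl)-3-(3,5-dimethoxyphenyl)-4-methoxy-2,3-dihydrobenzofuran-6-yl]-4-methoxy-2-(4-methoxyphenyl)-2,3-dihydrobenzofuran | Clc1cc(OC)c2c(c1)O[C@@H](c1ccc(OC)cc1)[C@@H]2c1cc(OC)c2c(c1)O[C@@H](c1ccc(OC)cc1OC)[C@@H]2c1cc(OC)cc(OC)c1 | intermediate
27 | 4-methoxystyrene | COc1ccc(C=C)cc1 | starting material
28 | (2R,3R)-3-[(2R,3R)-2-(2,4-dimethoxyphenyl)-3-(3,5-dimethoxyphenyl)-4-methoxy-2,3-dihydrobenzofuran-6-yl]-4-methoxy-2-(4-methoxyphenyl)-6-[(E)-2-(4-methoxyphenyl)ethenyl]-2,3-dihydrobenzofuran | COc1ccc(/C=C/c2cc(OC)c3c(c2)O[C@@H](c2ccc(OC)cc2)[C@@H]3c2cc(OC)c3c(c2)O[C@@H](c2ccc(OC)cc2OC)[C@@H]3c2cc(OC)cc(OC)c2)cc1 | intermediate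
29 | (2R,3R)-3-[(2R,3R)-2-(2,4-dihydroxyphenyl)-3-(3,5-dihydroxyphenyl)-4-hydroxy-2,3-dihydrobenzofuran-6-yl]-2-(4-hydroxyphenyl)-6-[(E)-2-(4-hydroxyphenyl)ethenyl]-2,3-dihydrobenzofuran-4-ol | Oc1ccc(/C=C/c2cc(O)c3c(c2)O[C@@H](c2ccc(O)cc2)[C@@H]3c2cc(O)c3c(c2)O[C@@H](c2ccc(O)cc2O)[C@@H]3c2cc(O)cc(O)c2)cc1 | target

## Step count and least certain steps

Total: 17 steps. Longest linear sequence: 12 steps (1, 2, 3, 9, 10, 11, 12, 13, 14, 15, 16, 17). The unit 2 branch (steps 4 to 8) joins at step 15.

**Step 6 (key step, the one step beyond known chemistry).**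
- What may go wrong: plain transmetalation of the benzofuranyl or aryl group from boron to palladium, since 2-heteroaryl boronates transfer readily. Attack at C3' may be slow because of the peri methoxy group. Lithiation may occur next to chlorine, followed by loss of LiCl. Face selection by the ligand may be poor on a substrate class for which it was not developed.
- Fallback, known chemistry throughout, from 17 back to 14: the logic of unit 1 is applied to unit 2. Methanolysis of 17 to 19 (here isolated) and Mitsunobu etherification with 2,4-dimethoxybenzyl alcohol (PPh3, DIAD, THF) give methyl 2-{4-chloro-2-[(2,4-dimethoxyphenyl)methoxy]-6-methoxyphenyl}acetate F1. Diazo transfer as in step 11 gives methyl 2-{4-chloro-2-[(2,4-dimethoxyphenyl)methoxy]-6-methoxyphenyl}-2-diazoacetate F2. Insertion with Rh2(S-PTTL)4 as in step 12 gives methyl (2R,3S)-6-chloro-2-(2,4-dimethoxyphenyl)-4-methoxy-2,3-dihydrobenzofuran-3-carboxylate F3. Epimerisation and saponification as in step 13 give (2R,3R)-6-chloro-2-(2,4-dimethoxyphenyl)-4-methoxy-2,3-dihydrobenzofuran-3-carboxylic acid F4. Its 4,5,6,7-tetrachloro-1,3-dioxoisoindolin-2-yl ester F5 is coupled with commercial 3,5-dimethoxyphenylboronic acid under the conditions of step 15, the aryl group entering anti to the C2' aryl group, to give 14.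

**Step 15.**
- What may go wrong: beta-hydride elimination or oxidation at C3 towards the aromatic 2-arylbenzofuran, which is driven by aromatisation. The boronic acid may be lost by protodeboronation and homocoupling, and face selection at the radical may be incomplete.
- Fallback from 15 and 24 back to 26: ipso iododeboronation of 15 with CuI, 1,10-phenanthroline and KI in aqueous MeOH under air gives (2R,3R)-2-(2,4-dimethoxyphenyl)-3-(3,5-dimethoxyphenyl)-6-iodo-4-methoxy-2,3-dihydrobenzofuran F6. An electrophilic iodinating agent is avoided because it would attack C5' or C7'. Acid 24 is converted with N-hydroxyphthalimide, DIC and DMAP into 1,3-dioxoisoindolin-2-yl (2R,3R)-6-chloro-4-methoxy-2-(4-methoxyphenyl)-2,3-dihydrobenzofuran-3-carboxylate F7. The two electrophiles are joined by nickel-catalysed reductive cross-electrophile coupling (NiBr2(dme), 4,4'-di-tert-butyl-2,2'-bipyridine, Zn, DMA, rt), in which the aryl iodide should react far faster than the aryl chloride, to give 26. No boronic acid is then exposed to base and heat.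

**Step 17.**
- What may go wrong: incomplete cleavage of some of the eight ethers, addition of HBr to the electron-rich stilbene or its cationic oligomerisation, and ring opening at O1'–C2' that does not reclose cleanly.
- Fallback from 26 to 29, which takes the stilbene out of the Lewis-acid step and lets the polyphenol be purified as a stable peracetate: BBr3 on 26 gives (2R,3R)-6-chloro-3-[(2R,3R)-2-(2,4-dihydroxyphenyl)-3-(3,5-dihydroxyphenyl)-4-hydroxy-2,3-dihydrobenzofuran-6-yl]-2-(4-hydroxyphenyl)-2,3-dihydrobenzofuran-4-ol F8. Ac2O and pyridine give its heptaacetate F9. A Heck reaction with 4-acetoxystyrene under the conditions of step 16 gives the octaacetate of the target F10. K2CO3 in MeOH at 0 °C under argon removes the acetates to give 29.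

**Step 12.**
- What may go wrong: loss of enantioselectivity because the second ortho substituent twists the aryl carbene out of the geometry for which the catalyst is known to work, and competing insertion into the C–H bonds of the neighbouring methoxy group.
- Fallback from 21 back to 24, by resolution in place of asymmetric catalysis: decomposition of 21 with achiral Rh2(OAc)4 gives 22 together with its antipode methyl (2S,3R)-6-chloro-4-methoxy-2-(4-methoxyphenyl)-2,3-dihydrobenzofuran-3-carboxylate F11. Step 13 applied to this racemate gives 24 together with (2S,3S)-6-chloro-4-methoxy-2-(4-methoxyphenyl)-2,3-dihydrobenzofuran-3-carboxylic acid F12. Crystallisation with one enantiomer of 1-phenylethylamine gives 1-phenylethylammonium (2R,3R)-6-chloro-4-methoxy-2-(4-methoxyphenyl)-2,3-dihydrobenzofuran-3-carboxylate F13, and acidification returns 24. The amine antipode whose salt with 24 is the less soluble would be chosen by trial.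

**Step 2.**
- What may go wrong: the second SNAr may be slow on the methoxy-deactivated ring, the aldehyde may disproportionate under base, and the glycolate may self-condense.
- Fallback from 2 back to 4 (then saponified to 5 as in step 2), by the classical salicylaldehyde route: excess NaOMe in refluxing MeOH gives 4-chloro-2,6-dimethoxybenzaldehyde F14. BCl3 in CH2Cl2 removes one methyl group through the chelate with the formyl oxygen to give 4-chloro-2-hydroxy-6-methoxybenzaldehyde F15. Methyl bromoacetate and K2CO3 in DMF at 90 °C (O-alkylation, then intramolecular aldol condensation) give 4.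

## Further compounds

F1 | step 6 | methyl 2-{4-chloro-2-[(2,4-dimethoxyphenyl)methoxy]-6-methoxyphenyl}acetate | COC(=O)Cc1c(OC)cc(Cl)cc1OCc1ccc(OC)cc1OC
F2 | step 6 | methyl 2-{4-chloro-2-[(2,4-dimethoxyphenyl)methoxy]-6-methoxyphenyl}-2-diazoacetate | COC(=O)C(=[N+]=[N-])c1c(OC)cc(Cl)cc1OCc1ccc(OC)cc1OC
F3 | step 6 | methyl (2R,3S)-6-chloro-2-(2,4-dimethoxyphenyl)-4-methoxy-2,3-dihydrobenzofuran-3-carboxylate | Clc1cc(OC)c2c(c1)O[C@@H](c1ccc(OC)cc1OC)[C@H]2C(=O)OC
F4 | step 6 | (2R,3R)-6-chloro-2-(2,4-dimethoxyphenyl)-4-methoxy-2,3-dihydrobenzofuran-3-carboxylic acid | Clc1cc(OC)c2c(c1)O[C@@H](c1ccc(OC)cc1OC)[C@@H]2C(=O)O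
F5 | step 6 | 4,5,6,7-tetrachloro-1,3-dioxoisoindolin-2-yl (2R,3R)-6-chloro-2-(2,4-dimethoxyphenyl)-4-methoxy-2,3-dihydrobenzofuran-3-carboxylate | Clc1cc(OC)c2c(c1)O[C@@H](c1ccc(OC)cc1OC)[C@@H]2C(=O)ON1C(=O)c2c(Cl)c(Cl)c(Cl)c(Cl)c2C1=O
F6 | step 15 | (2R,3R)-2-(2,4-dimethoxyphenyl)-3-(3,5-dimethoxyphenyl)-6-iodo-4-methoxy-2,3-dihydrobenzofuran | Ic1cc(OC)c2c(c1)O[C@@H](c1ccc(OC)cc1OC)[C@@H]2c1cc(OC)cc(OC)c1
F7 | step 15 | 1,3-dioxoisoindolin-2-yl (2R,3R)-6-chloro-4-methoxy-2-(4-methoxyphenyl)-2,3-dihydrobenzofuran-3-carboxylate | Clc1cc(OC)c2c(c1)O[C@@H](c1ccc(OC)cc1)[C@@H]2C(=O)ON1C(=O)c2ccccc2C1=O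
F8 | step 17 | (2R,3R)-6-chloro-3-[(2R,3R)-2-(2,4-dihydroxyphenyl)-3-(3,5-dihydroxyphenyl)-4-hydroxy-2,3-dihydrobenzofuran-6-yl]-2-(4-hydroxyphenyl)-2,3-dihydrobenzofuran-4-ol | Clc1cc(O)c2c(c1)O[C@@H](c1ccc(O)cc1)[C@@H]2c1cc(O)c2c(c1)O[C@@H](c1ccc(O)cc1O)[C@@H]2c1cc(O)cc(O)c1
F9 | step 17 | heptaacetate of F8 | Clc1cc(OC(C)=O)c2c(c1)O[C@@H](c1ccc(OC(C)=O)cc1)[C@@H]2c1cc(OC(C)=O)c2c(c1)O[C@@H](c1ccc(OC(C)=O)cc1OC(C)=O)[C@@H]2c1cc(OC(C)=O)cc(OC(C)=O)c1
F10 | step 17 | octaacetate of 29 | CC(=O)Oc1ccc(/C=C/c2cc(OC(C)=O)c3c(c2)O[C@@H](c2ccc(OC(C)=O)cc2)[C@@H]3c2cc(OC(C)=O)c3c(c2)O[C@@H](c2ccc(OC(C)=O)cc2OC(C)=O)[C@@H]3c2cc(OC(C)=O)cc(OC(C)=O)c2)cc1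
F11 | step 12 | methyl (2S,3R)-6-chloro-4-methoxy-2-(4-methoxyphenyl)-2,3-dihydrobenzofuran-3-carboxylate (antipode of 22) | Clc1cc(OC)c2c(c1)O[C@H](c1ccc(OC)cc1)[C@@H]2C(=O)OC
F12 | step 12 | (2S,3S)-6-chloro-4-methoxy-2-(4-methoxyphenyl)-2,3-dihydrobenzofuran-3-carboxylic acid (antipode of 24) | Clc1cc(OC)c2c(c1)O[C@H](c1ccc(OC)cc1)[C@H]2C(=O)O
F13 | step 12 | 1-phenylethylammonium (2R,3R)-6-chloro-4-methoxy-2-(4-methoxyphenyl)-2,3-dihydrobenzofuran-3-carboxylate (one amine enantiomer, its configuration not encoded in the SMILES) | Clc1cc(OC)c2c(c1)O[C@@H](c1ccc(OC)cc1)[C@@H]2C(=O)[O-].CC([NH3+])c1ccccc1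
F14 | step 2 | 4-chloro-2,6-dimethoxybenzaldehyde | COc1cc(Cl)cc(OC)c1C=O
F15 | step 2 | 4-chloro-2-hydroxy-6-methoxybenzaldehyde | COc1cc(Cl)cc(O)c1C=O
A1 | alternative 1 | (E)-4-[(2R,3R)-4-methoxy-2-(4-methoxyphenyl)-6-[(E)-4-methoxystyryl]-2,3-dihydrobenzofuran-3-yl]but-3-en-2-one | COc1ccc(/C=C/c2cc(OC)c3c(c2)O[C@@H](c2ccc(OC)cc2)[C@@H]3/C=C/C(C)=O)cc1
A2 | alternative 1 | methyl 6-[(2R,3R)-4-methoxy-2-(4-methoxyphenyl)-6-[(E)-4-methoxystyryl]-2,3-dihydrobenzofuran-3-yl]-2,4-dioxocyclohexane-1-carboxylate (ring centres unassigned) | COc1ccc(/C=C/c2cc(OC)c3c(c2)O[C@@H](c2ccc(OC)cc2)[C@@H]3C2CC(=O)CC(=O)C2C(=O)OC)cc1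
A3 | alternative 2 | bis-hydrazone of {4-bromo-2-methoxy-6-[(4-methoxyphenyl)methoxy]phenyl}{4-(3,5-dimethoxybenzoyl)-3-[(2,4-dimethoxyphenyl)methoxy]-5-methoxyphenyl}methanone | NN=C(c1c(OC)cc(Br)cc1OCc1ccc(OC)cc1)c1cc(OC)c(C(=NN)c2cc(OC)cc(OC)c2)c(OCc2ccc(OC)cc2OC)c1
A4 | alternative 2 | (2S,3R)-6-bromo-3-[(2S,3R)-2-(2,4-dimethoxyphenyl)-3-(3,5-dimethoxyphenyl)-4-methoxy-2,3-dihydrobenzofuran-6-yl]-4-methoxy-2-(4-methoxyphenyl)-2,3-dihydrobenzofuran (cis,cis) | Brc1cc(OC)c2c(c1)O[C@H](c1ccc(OC)cc1)[C@@H]2c1cc(OC)c2c(c1)O[C@H](c1ccc(OC)cc1OC)[C@@H]2c1cc(OC)cc(OC)c1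
A5 | alternative 3 | methyl 4-diazo-3,5-dioxocyclohexane-1-carboxylate | COC(=O)C1CC(=O)C(=[N+]=[N-])C(=O)C1
A6 | alternative 3 | (E)-1-[2-(3,5-dimethoxyphenyl)ethenyl]-2,4-dimethoxybenzene | COc1ccc(/C=C/c2cc(OC)cc(OC)c2)c(OC)c1
A7 | alternative 3 | methyl (2R,3R)-2-(2,4-dimethoxyphenyl)-3-(3,5-dimethoxyphenyl)-4-oxo-2,3,4,5,6,7-hexahydrobenzofuran-6-carboxylate (C6 epimers) | COC(=O)C1CC(=O)C2=C(C1)O[C@@H](c1ccc(OC)cc1OC)[C@@H]2c1cc(OC)cc(OC)c1
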